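**Plan**
- Retrosynthetic cuts, in order: (1) the four O–Si bonds; (2) in ring B (O2, C1, C6a, C3a, C3 of the furofuran) the C1–O2 bond, then the C1–aryl bond, back to bicyclic lactone 11 and aryllithium 21, which already carries the erythro glycerol ether; (3) in ring A (O5, C4, C3a, C6a, C6) the O5–C4 bond, back to a cyclopropane C3a–C4–C6a; (4) the cyclopropane and the lactone C–C bond, back to sinapyl α-formyl diazoacetate 8; (5) in the side chain C8''–OAr and C7''–C8''.
- Forward: the lactone ring and the cyclopropane form together in a carbene step; ring A follows by ring expansion of the cyclopropane; then hydrogenation, aryl addition, reduction, acid closure of ring B and desilylation.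
- Enabling feature: the syringyl group on C4 is a donor and C6a carries two carbonyl-level carbons (lactone C1 and the formyl carbon, later C6), so the C4–C6a bond of the cyclopropane ionises and the formyl oxygen becomes O5.
- Stereochemistry: C3a is set by a chiral cobalt catalyst (step 6); C4 (step 7), C6a (step 8) and C1 (step 16) are relayed from it; C7'' and C8'' come from an oxazolidinone-controlled syn-aldol (step 10) and inversion at C8'' (step 11).

Key step: step 7

Assumption: the antipode of the cobalt porphyrin used in step 6 is the one that gives the (1R,5S,6R) cyclopropane, and the chloroacetyl imide in step 10 follows the same facial sense as the propionyl imide in the boron aldol.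

Abbreviations: ArS = 3,5-dimethoxy-4-[tri(propan-2-yl)silyloxy]phenyl; ArG = 3-methoxy-4-[tri(propan-2-yl)silyloxy]phenyl; TIPS = tri(propan-2-yl)silyl; TBS = tert-butyldimethylsilyl.

**Step 1**
Reactants: 1 syringaldehyde (4-hydroxy-3,5-dimethoxybenzaldehyde)
Product: 2 3,5-dimethoxy-4-[tri(propan-2-yl)silyloxy]benzaldehyde
Conditions: TIPSCl, imidazole, DMAP (cat.), DMF, 50 °C
Reagents that add atoms: chlorotri(propan-2-yl)silane, CC(C)[Si](Cl)(C(C)C)C(C)C
Why: O-silylation masks the phenol for the base, hydride and carbene steps, leaves the para oxygen a donor and is removable by fluoride at the end.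

**Step 2**
Reactants: 2 3,5-dimethoxy-4-[tri(propan-2-yl)silyloxy]benzaldehyde
Product: 3 ethyl (E)-3-ArS-prop-2-enoate
Conditions: (EtO)2P(O)CH2CO2Et, NaH, THF, 0 °C to rt
Reagents that add atoms: triethyl phosphonoacetate, CCOC(=O)CP(=O)(OCC)OCC
Why: Horner–Wadsworth–Emmons olefination of an aromatic aldehyde with a stabilised phosphonate anion should give the E enoate, whose geometry later places aryl trans to CH2O on the cyclopropane.

**Step 3**
Reactants: 3 ethyl (E)-3-ArS-prop-2-enoate
Product: 4 (E)-3-ArS-prop-2-en-1-ol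
Conditions: iBu2AlH (2.2 equiv), CH2Cl2, −78 °C; aq. potassium sodium tartrate
Reagents that add atoms: none
Why: 1,2-reduction of the enoate by the aluminium hydride at low temperature gives the allylic alcohol without touching the alkene or the aryl silyl ether.

**Step 4**
Reactants: 4 (E)-3-ArS-prop-2-en-1-ol
Product: 6 (E)-3-ArS-prop-2-en-1-yl 2-diazoacetate, via glyoxylate tosylhydrazone ester 5 (not isolated)
Conditions: TsNHN=CHCOCl, PhNMe2, CH2Cl2, 0 °C; then Et3N, 0 °C to rt
Reagents that add atoms: 2-[2-(4-methylbenzenesulfonyl)hydrazinylidene]acetyl chloride, Cc1ccc(cc1)S(=O)(=O)N/N=C/C(=O)Cl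
Why: acylation of the alcohol by the hydrazone acid chloride and base-induced loss of sulfinate (Bamford–Stevens-type fragmentation) is the standard one-flask route to allylic diazoacetates.

**Step 5**
Reactants: 6 (E)-3-ArS-prop-2-en-1-yl 2-diazoacetate
Product: 8 (E)-3-ArS-prop-2-en-1-yl 2-diazo-3-oxopropanoate, via diazo iminium chloride 7 (not isolated)
Conditions: (chloromethylene)dimethyliminium chloride, 2,6-di-tert-butyl-4-methylpyridine, CHCl3, 0 °C to rt; then 10% aq. AcOH
Reagents that add atoms: (chloromethylene)dimethyliminium chloride, C[N+](C)=CCl.[Cl-]; water, O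
Why: Vilsmeier formylation at the nucleophilic diazo carbon and hydrolysis of iminium 7 give the acceptor/acceptor diazo compound, while the hindered pyridine takes up HCl so that the acid-labile sinapyl ester should survive.

**Step 6**
Reactants: 8 (E)-3-ArS-prop-2-en-1-yl 2-diazo-3-oxopropanoate
Product: 9 (1R,5S,6R)-6-ArS-2-oxo-3-oxabicyclo[3.1.0]hexane-1-carbaldehyde
Conditions: [Co(3,5-DitBu-ChenPhyrin)] (divalent cobalt complex of a D2-symmetric chiral amidoporphyrin, 2 mol%), DMAP (0.5 equiv), toluene, rt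
Reagents that add atoms: none
Why: intramolecular cyclopropanation by cobalt metalloradical catalysis (known for allyl α-acceptor diazoacetates and for α-formyl diazoacetates): the cobalt-bound carbon radical adds 5-exo-trig to the alkene inside the chiral porphyrin pocket and sets C5, the benzylic radical closes 3-exo-tet, and the E alkene places aryl trans to C4.

**Step 7**
Reactants: 9 (1R,5S,6R)-6-ArS-2-oxo-3-oxabicyclo[3.1.0]hexane-1-carbaldehyde
Product: 10 (3aS,4R)-4-ArS-3a,4-dihydro-1H,3H-furo[3,4-c]furan-1-one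
Conditions: Sc(OTf)3 (10 mol%), CH2Cl2, 0 °C to rt
Reagents that add atoms: none
Why: Sc(OTf)3 chelates the formyl and lactone carbonyl groups on C1, the C1–C6 bond heterolyses to a benzylic cation (stabilised through the para silyloxy oxygen) and a scandium 1,3-dicarbonyl enolate, and the formyl oxygen closes onto the cation, so that the three-membered ring C1–C5–C6 grows by the atoms O and CH into the 2,3-dihydrofuran ring A, driven by release of the bicyclo[3.1.0] strain and formation of a vinylogous carbonate. The closest known reaction type is the Lewis acid-catalysed Cloke–Wilson rearrangement of donor–acceptor cyclopropyl aldehydes and ketones. Ring A closes at oxygen in a 5-(enolendo)-exo-trig mode. The re-formed stereocentre C4 is controlled by C3a (the former C5), the only centre that persists through the zwitterion: oxygen bonds to the lobe of the cation from which C1 departed, so aryl stays trans to the lactone CH2, which is also the less hindered exo arrangement. The step needs closure by the formyl oxygen and not the lactone carbonyl oxygen, which the substrate secures because the latter would give a bridged bicyclo[2.2.1] ketene acetal with a bridgehead double bond; catalytic acid at low temperature should suppress proton loss and arylation at the cation.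

**Step 8**
Reactants: 10 (3aS,4R)-4-ArS-3a,4-dihydro-1H,3H-furo[3,4-c]furan-1-one
Product: 11 (3aS,4R,6aS)-4-ArS-tetrahydro-1H,3H-furo[3,4-c]furan-1-one
Conditions: H2 (1 atm), 5% Rh/Al2O3, EtOAc, rt
Reagents that add atoms: none
Why: heterogeneous hydrogenation of the push–pull alkene delivers hydrogen syn on the face of H-3a (the other face is blocked by C3) to give the cis-fused lactone, which is also the thermodynamic epimer at the enolisable C6a; rhodium is chosen over palladium to spare the benzylic C–O bond.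

**Step 9**
Reactants: 12 vanillin (4-hydroxy-3-methoxybenzaldehyde)
Product: 13 3-methoxy-4-[tri(propan-2-yl)silyloxy]benzaldehyde
Conditions: TIPSCl, imidazole, DMF, rt
Reagents that add atoms: chlorotri(propan-2-yl)silane, CC(C)[Si](Cl)(C(C)C)C(C)C
Why: O-silylation gives a phenol protecting group that should tolerate the aldol, the phenoxide substitution and the aryllithium step.

**Step 10**
Reactants: 14 (4S)-4-benzyl-3-(chloroacetyl)-1,3-oxazolidin-2-one; 13 3-methoxy-4-[tri(propan-2-yl)silyloxy]benzaldehyde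
Product: 16 (4S)-4-benzyl-3-[(2S,3R)-2-chloro-3-hydroxy-3-ArG-propanoyl]-1,3-oxazolidin-2-one, via Z boron enolate 15 (not isolated)
Conditions: Bu2BOTf, Et3N, CH2Cl2, −78 °C; 13, −78 to 0 °C; pH 7 buffer, MeOH, 30% H2O2, 0 °C
Reagents that add atoms: none
Why: Evans syn-aldol reaction, in which the Z boron enolate 15 reacts through a closed chair transition state on the face away from the benzyl group and sets C2 and C3 of the chlorohydrin together.

**Step 11**
Reactants: 16 (4S)-4-benzyl-3-[(2S,3R)-2-chloro-3-hydroxy-3-ArG-propanoyl]-1,3-oxazolidin-2-one; 17 4-bromo-2-methoxyphenol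
Product: 18 (4S)-4-benzyl-3-[(2R,3R)-2-(4-bromo-2-methoxyphenoxy)-3-hydroxy-3-ArG-propanoyl]-1,3-oxazolidin-2-one
Conditions: 17 (2 equiv), Cs2CO3 (1 equiv), DMF, 0 °C to rt
Reagents that add atoms: none
Why: bimolecular substitution of the α-chloro imide by the phenoxide with inversion at C2 (the same type as the azide displacement on such halohydrins) turns the syn chlorohydrin into the anti (erythro) aryl ether; phenoxide is too weak a base to form the alkoxide needed for retro-aldol, and allylic strain in the imide disfavours enolisation.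

**Step 12**
Reactants: 18 (4S)-4-benzyl-3-[(2R,3R)-2-(4-bromo-2-methoxyphenoxy)-3-hydroxy-3-ArG-propanoyl]-1,3-oxazolidin-2-one
Product: 19 (1R,2S)-2-(4-bromo-2-methoxyphenoxy)-1-ArG-propane-1,3-diol
Conditions: LiBH4, H2O (1 equiv), Et2O/THF, 0 °C
Reagents that add atoms: none
Why: reductive cleavage of the N-acyl oxazolidinone by LiBH4 gives the primary alcohol and returns the auxiliary without touching either stereocentre or the aryl bromide.

**Step 13**
Reactants: 19 (1R,2S)-2-(4-bromo-2-methoxyphenoxy)-1-ArG-propane-1,3-diol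
Product: 20 bis-TBS ether of 19 (1-O and 3-O silylated)
Conditions: TBSOTf (2.5 equiv), 2,6-lutidine, CH2Cl2, −78 to 0 °C
Reagents that add atoms: tert-butyldimethylsilyl trifluoromethanesulfonate, CC(C)(C)[Si](C)(C)OS(=O)(=O)C(F)(F)F
Why: the silyl triflate silylates both the primary and the hindered benzylic hydroxyl, giving a fragment whose protecting groups all fall to fluoride.

**Step 14**
Reactants: 20 bis-TBS ether of 19; 11 (3aS,4R,6aS)-4-ArS-tetrahydro-1H,3H-furo[3,4-c]furan-1-one
Product: 22 (3aS,4R,6aS)-1-aryl-4-ArS-tetrahydro-1H,3H-furo[3,4-c]furan-1-ol (aryl = the side-chain arene of 20; both C1 epimers, in equilibrium with the hydroxy ketone), via aryllithium 21 (not isolated)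
Conditions: 20, tBuLi (2.0 equiv), THF, −78 °C; 11, −78 °C; aq. NH4Cl
Reagents that add atoms: none
Why: bromine–lithium exchange followed by addition of the aryllithium to the lactone carbonyl, where the tetrahedral lithium alkoxide resists a second addition at −78 °C; the hemiketal carbon is not controlled and need not be.

**Step 15**
Reactants: 22 lactol (hydroxy ketone tautomer)
Product: 23 (2R,3S,4S)-2-ArS-3-(hydroxymethyl)-4-[aryl(hydroxy)methyl]oxolane (both carbinol epimers)
Conditions: NaBH4, MeOH/THF, 0 °C to rt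
Reagents that add atoms: none
Why: borohydride reduces the open hydroxy ketone tautomer to the 1,4-diol; the new carbinol configuration is irrelevant because it is erased in step 16.

**Step 16**
Reactants: 23 diol
Product: 24 (1R,3aS,4R,6aS)-1-aryl-4-ArS-tetrahydro-1H,3H-furo[3,4-c]furan (fully silylated target)
Conditions: camphorsulfonic acid (10 mol%), 4 Å molecular sieves, CH2Cl2, 0 °C
Reagents that add atoms: none
Why: acid-catalysed ionisation of the 4-alkoxy-3-methoxybenzylic alcohol and 5-exo-trig capture of the cation by the cis primary hydroxyl (the closure mode of the quinone methides that give pinoresinol-type lignans) closes ring B with the aryl group on the convex (exo) side, so C1 is set by the bicycle; catalytic acid at 0 °C should leave the silyl ethers and the ring A benzylic ether intact and keep C-arylation by the syringyl ring out.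

**Step 17**
Reactants: 24 fully silylated target
Product: 25 target
Conditions: Bu4NF (6 equiv), AcOH (6 equiv), THF, 0 °C to rt
Reagents that add atoms: none
Why: fluoride cleaves the two aryl TIPS and two alkyl TBS ethers in one operation, and acetic acid buffers the phenoxides so that the p-hydroxybenzylic ethers are not opened through quinone methides.

**Compound list**
1 | syringaldehyde | COc1cc(C=O)cc(OC)c1O | starting material
2 | 3,5-dimethoxy-4-(TIPS-oxy)benzaldehyde | COc1cc(C=O)cc(OC)c1O[Si](C(C)C)(C(C)C)C(C)C | intermediate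
3 | ethyl (E)-3-ArS-prop-2-enoate | CCOC(=O)/C=C/c1cc(OC)c(O[Si](C(C)C)(C(C)C)C(C)C)c(OC)c1 | intermediate
4 | (E)-3-ArS-prop-2-en-1-ol | OC/C=C/c1cc(OC)c(O[Si](C(C)C)(C(C)C)C(C)C)c(OC)c1 | intermediate
5 | (E)-3-ArS-prop-2-en-1-yl glyoxylate tosylhydrazone | Cc1ccc(cc1)S(=O)(=O)N/N=C/C(=O)OC/C=C/c1cc(OC)c(O[Si](C(C)C)(C(C)C)C(C)C)c(OC)c1 | intermediate
6 | (E)-3-ArS-prop-2-en-1-yl 2-diazoacetate | [N-]=[N+]=CC(=O)OC/C=C/c1cc(OC)c(O[Si](C(C)C)(C(C)C)C(C)C)c(OC)c1 | intermediate
7 | N,N-dimethyliminium chloride of 8 (C3 iminium) | C[N+](C)=CC(=[N+]=[N-])C(=O)OC/C=C/c1cc(OC)c(O[Si](C(C)C)(C(C)C)C(C)C)c(OC)c1.[Cl-] | intermediate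
8 | (E)-3-ArS-prop-2-en-1-yl 2-diazo-3-oxopropanoate | O=CC(=[N+]=[N-])C(=O)OC/C=C/c1cc(OC)c(O[Si](C(C)C)(C(C)C)C(C)C)c(OC)c1 | intermediate
9 | (1R,5S,6R)-6-ArS-2-oxo-3-oxabicyclo[3.1.0]hexane-1-carbaldehyde | O=C1OC[C@@H]2[C@@]1(C=O)[C@H]2c3cc(OC)c(O[Si](C(C)C)(C(C)C)C(C)C)c(OC)c3 | intermediate
10 | (3aS,4R)-4-ArS-3a,4-dihydro-1H,3H-furo[3,4-c]furan-1-one | O=C1OC[C@@H]2C1=CO[C@H]2c3cc(OC)c(O[Si](C(C)C)(C(C)C)C(C)C)c(OC)c3 | intermediate
11 | (3aS,4R,6aS)-4-ArS-tetrahydro-1H,3H-furo[3,4-c]furan-1-one | O=C1OC[C@@H]2[C@H]1CO[C@H]2c3cc(OC)c(O[Si](C(C)C)(C(C)C)C(C)C)c(OC)c3 | intermediate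
12 | vanillin | COc1cc(C=O)ccc1O | starting material
13 | 3-methoxy-4-(TIPS-oxy)benzaldehyde | COc1cc(C=O)ccc1O[Si](C(C)C)(C(C)C)C(C)C | intermediate
14 | (4S)-4-benzyl-3-(chloroacetyl)-1,3-oxazolidin-2-one | ClCC(=O)N1C(=O)OC[C@@H]1Cc2ccccc2 | starting material
15 | Z dibutylboron enolate of 14 | CCCCB(CCCC)O/C(=C\Cl)N1C(=O)OC[C@@H]1Cc2ccccc2 | intermediate
16 | (4S)-4-benzyl-3-[(2S,3R)-2-chloro-3-hydroxy-3-ArG-propanoyl]-1,3-oxazolidin-2-one | COc1cc([C@@H](O)[C@H](Cl)C(=O)N2C(=O)OC[C@@H]2Cc3ccccc3)ccc1O[Si](C(C)C)(C(C)C)C(C)C | intermediate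
17 | 4-bromo-2-methoxyphenol | COc1cc(Br)ccc1O | starting material
18 | (4S)-4-benzyl-3-[(2R,3R)-2-(4-bromo-2-methoxyphenoxy)-3-hydroxy-3-ArG-propanoyl]-1,3-oxazolidin-2-one | COc1cc([C@@H](O)[C@H](C(=O)N2C(=O)OC[C@@H]2Cc3ccccc3)Oc4ccc(Br)cc4OC)ccc1O[Si](C(C)C)(C(C)C)C(C)C | intermediate
19 | (1R,2S)-2-(4-bromo-2-methoxyphenoxy)-1-ArG-propane-1,3-diol | COc1cc([C@@H](O)[C@H](CO)Oc2ccc(Br)cc2OC)ccc1O[Si](C(C)C)(C(C)C)C(C)C | intermediate
20 | bis-TBS ether of 19 | COc1cc([C@@H](O[Si](C)(C)C(C)(C)C)[C@H](CO[Si](C)(C)C(C)(C)C)Oc2ccc(Br)cc2OC)ccc1O[Si](C(C)C)(C(C)C)C(C)C | intermediate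
21 | aryllithium from 20 | COc1cc([C@@H](O[Si](C)(C)C(C)(C)C)[C@H](CO[Si](C)(C)C(C)(C)C)Oc2ccc([Li])cc2OC)ccc1O[Si](C(C)C)(C(C)C)C(C)C | intermediate
22 | (3aS,4R,6aS)-1-aryl-4-ArS-tetrahydro-1H,3H-furo[3,4-c]furan-1-ol, C1 epimers | COc1cc([C@@H](O[Si](C)(C)C(C)(C)C)[C@H](CO[Si](C)(C)C(C)(C)C)Oc2ccc(C3(O)OC[C@@H]4[C@H]3CO[C@H]4c5cc(OC)c(O[Si](C(C)C)(C(C)C)C(C)C)c(OC)c5)cc2OC)ccc1O[Si](C(C)C)(C(C)C)C(C)C | intermediate
23 | (2R,3S,4S)-2-ArS-3-(hydroxymethyl)-4-[aryl(hydroxy)methyl]oxolane, carbinol epimers | COc1cc([C@@H](O[Si](C)(C)C(C)(C)C)[C@H](CO[Si](C)(C)C(C)(C)C)Oc2ccc(C(O)[C@@H]3CO[C@@H](c4cc(OC)c(O[Si](C(C)C)(C(C)C)C(C)C)c(OC)c4)[C@@H]3CO)cc2OC)ccc1O[Si](C(C)C)(C(C)C)C(C)C | intermediate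
24 | fully silylated target, (1R,3aS,4R,6aS) core | COc1cc([C@@H](O[Si](C)(C)C(C)(C)C)[C@H](CO[Si](C)(C)C(C)(C)C)Oc2ccc([C@@H]3OC[C@@H]4[C@H]3CO[C@H]4c5cc(OC)c(O[Si](C(C)C)(C(C)C)C(C)C)c(OC)c5)cc2OC)ccc1O[Si](C(C)C)(C(C)C)C(C)C | intermediate
25 | (1R,2S)-1-(4-hydroxy-3-methoxyphenyl)-2-{4-[(1R,3aS,4R,6aS)-4-(4-hydroxy-3,5-dimethoxyphenyl)tetrahydro-1H,3H-furo[3,4-c]furan-1-yl]-2-methoxyphenoxy}propane-1,3-diol | COc1cc([C@@H](O)[C@H](CO)Oc2ccc([C@@H]3OC[C@@H]4[C@H]3CO[C@H]4c3cc(OC)c(O)c(OC)c3)cc2OC)ccc1O | target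

Total step count: 17. Longest linear sequence: 12 steps (steps 1 to 8, then 14 to 17).

**Steps most likely to fail**

Step 6. The radical addition of the cobalt carbene to the alkene may lose facial control (low enantiomeric purity), or the carbene may be diverted by its own formyl group. The fallback gives up catalyst control for resolution. It sets out from 8: Rh2(OAc)4 (1 mol%) in CH2Cl2 at rt should give the racemic cyclopropane, that is 9 together with the (1S,5R,6S)-cyclopropane aldehyde F1. Steps 7 and 8 on the racemate should give, beside 10 and 11, the (3aR,4S)-dihydrofuranone F2 and the (3aR,4S,6aR)-lactone F3. The racemic lactone is resolved by preparative chromatography on a chiral stationary phase, F3 is discarded, and the route is rejoined at 11.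

Step 8. The benzylic C4–O5 bond, which is also the leaving group of a vinylogous ester, may be hydrogenolysed, or the push–pull alkene may stall on the catalyst. The fallback avoids the enol ether altogether. It sets out from 9: NaBH4 in MeOH at −40 °C should reduce only the aldehyde, giving the (1R,5S,6R)-1-(hydroxymethyl) cyclopropane lactone F4. BF3·OEt2 (or Sc(OTf)3) in CH2Cl2 from −40 to 0 °C should then ionise the C1–C6 bond; the primary hydroxyl captures the benzylic cation (the known Lewis acid opening of such aryl cyclopropane lactones by alcohols, here intramolecular) and the lactone enol is protonated on the convex face. This gives 11 directly, where the route is rejoined.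

Step 11. The phenoxide or carbonate may deprotonate the α-carbon (epimerisation), the β-hydroxy imide may cleave by retro-aldol, or chloride exchange may erode the configuration before the ether forms. The fallback builds the aryl ether first and corrects C7'' afterwards. It sets out from 17 and 13:
- Alkylation of 17 with commercial (4R)-4-benzyl-3-(chloroacetyl)-1,3-oxazolidin-2-one (K2CO3, acetone) should give the (4R)-N-(aryloxyacetyl) imide F5.
- Evans syn-aldol of F5 with 13 (Bu2BOTf, iPr2NEt) should give the (2R,3S) syn adduct F6.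
- LiBH4 should give the (1S,2S) threo diol F7.
- DDQ should oxidise the electron-rich benzylic alcohol selectively to the (2S) ketone F8.
- NaBH4 reduction of F8, which favours the erythro alcohol in 2-aryloxy-3-hydroxypropiophenones, followed by chromatographic removal of the threo isomer, rejoins the route at 19.

**Further compounds**
F1 | step 6 | (1S,5R,6S)-6-ArS-2-oxo-3-oxabicyclo[3.1.0]hexane-1-carbaldehyde | O=C1OC[C@H]2[C@]1(C=O)[C@@H]2c3cc(OC)c(O[Si](C(C)C)(C(C)C)C(C)C)c(OC)c3
F2 | step 6 | (3aR,4S)-4-ArS-3a,4-dihydro-1H,3H-furo[3,4-c]furan-1-one | O=C1OC[C@H]2C1=CO[C@@H]2c3cc(OC)c(O[Si](C(C)C)(C(C)C)C(C)C)c(OC)c3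
F3 | step 6 | (3aR,4S,6aR)-4-ArS-tetrahydro-1H,3H-furo[3,4-c]furan-1-one | O=C1OC[C@H]2[C@@H]1CO[C@@H]2c3cc(OC)c(O[Si](C(C)C)(C(C)C)C(C)C)c(OC)c3
F4 | step 8 | (1R,5S,6R)-6-ArS-1-(hydroxymethyl)-3-oxabicyclo[3.1.0]hexan-2-one | O=C1OC[C@@H]2[C@@]1(CO)[C@H]2c3cc(OC)c(O[Si](C(C)C)(C(C)C)C(C)C)c(OC)c3
F5 | step 11 | (4R)-4-benzyl-3-[2-(4-bromo-2-methoxyphenoxy)acetyl]-1,3-oxazolidin-2-one | COc1cc(Br)ccc1OCC(=O)N1C(=O)OC[C@H]1Cc2ccccc2
F6 | step 11 | (4R)-4-benzyl-3-[(2R,3S)-2-(4-bromo-2-methoxyphenoxy)-3-hydroxy-3-ArG-propanoyl]-1,3-oxazolidin-2-one | COc1cc([C@H](O)[C@H](C(=O)N2C(=O)OC[C@H]2Cc3ccccc3)Oc4ccc(Br)cc4OC)ccc1O[Si](C(C)C)(C(C)C)C(C)C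
F7 | step 11 | (1S,2S)-2-(4-bromo-2-methoxyphenoxy)-1-ArG-propane-1,3-diol | COc1cc([C@H](O)[C@H](CO)Oc2ccc(Br)cc2OC)ccc1O[Si](C(C)C)(C(C)C)C(C)C
F8 | step 11 | (2S)-2-(4-bromo-2-methoxyphenoxy)-3-hydroxy-1-ArG-propan-1-one | COc1cc(C(=O)[C@H](CO)Oc2ccc(Br)cc2OC)ccc1O[Si](C(C)C)(C(C)C)C(C)C
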